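Once the fast first minutes of these runs are over, a leftover remains: target still moves a little, and how it moves depends on the catalyst.

the same everywhere: substrate 0.78 M
- alpha: catalyst 2.7 mM; run made earlier
- zeta: catalyst 8.2 mM; run made earlier
- beta: catalyst 19 mM; run made earlier
- Monday's: catalyst 3.0 mM; time 80 min
- Wednesday's: catalyst 6.0 mM; time 80 min
- Friday's: catalyst 15 mM; time 80 min
- Tuesday's: catalyst 25 mM; time 80 min

| run | time / min | target / % |
|---|---|---|
| alpha | 8.00 | 24.9 |
| alpha | 15.0 | 29.3 |
| alpha | 25.0 | 31.0 |
| alpha | 30.0 | 31.7 |
| alpha | 40.0 | 32.3 |
| zeta | 4.00 | 26.4 |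
| zeta | 10.0 | 29.7 |
| zeta | 20.0 | 30.7 |
| zeta | 30.0 | 32.2 |
| zeta | 40.0 | 33.2 |
| beta | 4.00 | 28.6 |
| beta | 10.0 | 30.8 |
| beta | 20.0 | 31.9 |
| beta | 30.0 | 32.4 |
| beta | 40.0 | 32.0 |

(standard deviation of a reading: 0.3 percentage points)

- "hardly changes" means that all values lie within two and a half points (for a concentration: within two and a half percent of the largest)

* amount of target at the end, in percent of the substrate charged for Monday's, Wednesday's, Friday's, Tuesday's, in this order
* the shape of the row from first to last (hardly changes / rises, then falls / falls all the way / falls, then rises / rises all the way)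

I build the flask one process at a time, starting with the main step, substrate to target over catalyst. Its pace goes with [catalyst]: alpha, at 2.7 mM, reads 24.9% after 8.00 min, while beta, at 19 mM, reads 28.6% after 4.00 min. Yet zeta and beta lie close together at 10.0 min, at 29.7% and 30.8%, so this step by itself gives me a flat row.

Next I add a slow feed of target. Between 20.0 min and 40.0 min, zeta climbs from 30.7% to 33.2%, which is 0.00125 /min as a fraction of the charge. Beta climbs more slowly than zeta over the same span, at 5.00 × 10⁻⁵ /min.

A feed that fades sooner at higher [catalyst] is one reading of that, and these readings leave it open; I commit to the other and add a drain on target, a pseudo-first-order loss that grows with [catalyst]. Dividing the difference of the two slopes by the difference of the two loadings gives the drain per millimolar, 1.11 × 10⁻⁴ /min/mM, give or take 2.78 × 10⁻⁵ /min/mM from the scatter. Over that span, feed and drain cancel at a balance loading of 19.5 mM, a value read off these two slopes that belongs to this span. Tuesday's lies above it, so, carrying that span's feed and drain on to 80 min from beta's last reading, I reckon 29.5% for Tuesday's. Alpha creeps at 8.67 × 10⁻⁴ /min, slower than the line allows, so I let the feed fade and put Monday's just above zeta's last 33.2%. My row falls all the way.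

The forecast gives 33.6%, 33.6%, 32.8% and 32.3%, shape hardly changes, on a ceiling “reached sooner with more catalyst”, where I have a falling row.

The flask gives 34.5%, 33.7%, 30.8% and 27.9%, shape falls all the way.

    substrate + catalyst ⇌ target + catalyst, rate k1*[substrate]*[catalyst] forward; the back reaction follows from the equilibrium constant (K = 13.0, k = 0.440 /M/s)
    target ⇌ isomer of the product (K = 1.60, k = 2.10 × 10⁻⁴ /s)
    isomer of the product + catalyst ⇌ substrate + catalyst, rate k3*[catalyst]*[isomer of the product] forward; the back reaction follows from the equilibrium constant (k = 0.0550 /M/s)
    catalyst + target → catalyst + over-reaction product (k = 0.00560 /M/s)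

At 80.0 min, Tuesday's flask holds 20.2% of over-reaction product. My drain per millimolar, 1.11 × 10⁻⁴ /min/mM, times Friday's 15 mM and 80 min gives 13.3%, and Friday's flask holds 12.5% of over-reaction product.

(All runs were generated by integration for substances that don't exist.)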